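The dihydrofuran ring is disconnected at C2–O1 (benzofuran numbering: O1, aryl-bearing C2, CH2OH-bearing C3; ring A is the fused benzene ring). The feature exploited is the 4-hydroxy-3,5-dimethoxyphenyl ring on C2: oxidation converts it into a para-quinone methide whose exocyclic carbon is C2, positioned for five-membered closure by the ring A phenol oxygen. In one operation, Ag2O oxidation and intramolecular phenol addition form the C2–O1 bond, close the ring and set C2 trans to the existing C3 centre. The precursor is an open-chain diphenol: a (2R)-2-aryl-3-arylpropanol silyl ether already carrying the propanoate chain, assembled by auxiliary-controlled benzylation of a ring A arylacetic acid.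

Key step: step 14

Remark: CIP analysis gives the target as (2S,3R) with the C2 aryl and C3 CH2OH groups trans; the open-chain centre that becomes C3 is R throughout and chelate-controlled alkylation delivers it from the (R)-benzyl oxazolidinone, so no structure needed correction.

Step 1
Reactants: 1 4-bromo-2-methoxyphenol; 2 allyl bromide
Product: 3 1-(allyloxy)-4-bromo-2-methoxybenzene
Conditions: K2CO3, acetone, reflux
Reagents that add atoms: none
Why: Williamson ether synthesis, in which the phenoxide should displace the allylic bromide cleanly at oxygen.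

Step 2
Reactants: 3 1-(allyloxy)-4-bromo-2-methoxybenzene
Product: 4 2-allyl-4-bromo-6-methoxyphenol
Conditions: PhNEt2, 190 °C
Reagents that add atoms: none
Why: Aromatic Claisen rearrangement ([3,3]-sigmatropic shift, then rearomatisation) should deliver the allyl group to the only free ortho carbon, since the other ortho position carries OMe and the para position carries Br.

Step 3
Reactants: 4 2-allyl-4-bromo-6-methoxyphenol
Product: 5 1-allyl-2-(benzyloxy)-5-bromo-3-methoxybenzene
Conditions: BnBr, K2CO3, DMF, 60 °C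
Reagents that add atoms: benzyl bromide, BrCc1ccccc1
Why: Williamson benzylation gives an aryl benzyl ether that tolerates enolate, hydride and Heck conditions and is removed later by hydrogenolysis.

Step 4
Reactants: 5 1-allyl-2-(benzyloxy)-5-bromo-3-methoxybenzene
Product: 7 [2-(benzyloxy)-5-bromo-3-methoxyphenyl]acetic acid, via arylacetaldehyde 6 (not isolated)
Conditions: O3, MeCN/H2O (9:1), 0 °C; then NaClO2, NaH2PO4, 0 °C to rt
Reagents that add atoms: ozone, [O-][O+]=O; water, O; sodium chlorite (NaClO2), [Na+].[O-]Cl=O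
Why: Ozonolysis in aqueous acetonitrile, where water traps the carbonyl oxide, should give the aldehyde and H2O2 directly, and Pinnick oxidation in the same flask converts the labile arylacetaldehyde to the acid with the H2O2 acting as hypochlorite scavenger.

Step 5
Reactants: 7 [2-(benzyloxy)-5-bromo-3-methoxyphenyl]acetic acid; 8 (R)-4-benzyl-1,3-oxazolidin-2-one
Product: 10 (4R)-4-benzyl-3-{[2-(benzyloxy)-5-bromo-3-methoxyphenyl]acetyl}-1,3-oxazolidin-2-one, via mixed pivalic anhydride 9 (not isolated)
Conditions: PivCl, Et3N, THF, −20 °C; then 8, LiCl, −20 °C to rt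
Reagents that add atoms: none
Why: N-acylation of the oxazolidinone through a mixed anhydride (LiCl/Et3N activation) should occur at the arylacetyl carbonyl because the pivaloyl carbonyl is shielded by the tert-butyl group.

Step 6
Reactants: 11 syringaldehyde
Product: 12 4-(benzyloxy)-3,5-dimethoxybenzaldehyde
Conditions: BnBr, K2CO3, DMF, 60 °C
Reagents that add atoms: benzyl bromide, BrCc1ccccc1
Why: Williamson benzylation masks the syringyl phenol, which would otherwise make the derived benzylic bromide eliminate to a quinone methide.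

Step 7
Reactants: 12 4-(benzyloxy)-3,5-dimethoxybenzaldehyde
Product: 13 [4-(benzyloxy)-3,5-dimethoxyphenyl]methanol
Conditions: NaBH4, MeOH, 0 °C
Reagents that add atoms: none
Why: Borohydride reduction of an aromatic aldehyde to the benzylic alcohol is routine and leaves the ethers untouched.

Step 8
Reactants: 13 [4-(benzyloxy)-3,5-dimethoxyphenyl]methanol
Product: 14 2-(benzyloxy)-5-(bromomethyl)-1,3-dimethoxybenzene
Conditions: PBr3, CH2Cl2, 0 °C
Reagents that add atoms: phosphorus tribromide, BrP(Br)Br
Why: Bromination through the phosphite ester should convert the activated benzylic alcohol to the bromide under mild conditions, and the bromide is used freshly because it is electron-rich and labile.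

Step 9
Reactants: 10 (4R)-4-benzyl-3-{[2-(benzyloxy)-5-bromo-3-methoxyphenyl]acetyl}-1,3-oxazolidin-2-one; 14 2-(benzyloxy)-5-(bromomethyl)-1,3-dimethoxybenzene
Product: 16 (4R)-4-benzyl-3-[(2R)-2-[2-(benzyloxy)-5-bromo-3-methoxyphenyl]-3-[4-(benzyloxy)-3,5-dimethoxyphenyl]propanoyl]-1,3-oxazolidin-2-one, via sodium Z-enolate 15 (not isolated)
Conditions: NaN(SiMe3)2, THF, −78 °C; then 14, −78 to −40 °C; AcOH quench at −78 °C
Reagents that add atoms: none
Why: Evans asymmetric alkylation, in which the Z-enolate 15 is held in a sodium chelate with the oxazolidinone carbonyl, the C4 benzyl group of the (R)-auxiliary blocks one face and the benzylic bromide attacks the other, which sets the future C3 centre as R.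

Step 10
Reactants: 16 (4R)-4-benzyl-3-[(2R)-2-[2-(benzyloxy)-5-bromo-3-methoxyphenyl]-3-[4-(benzyloxy)-3,5-dimethoxyphenyl]propanoyl]-1,3-oxazolidin-2-one
Product: 17 (2R)-2-[2-(benzyloxy)-5-bromo-3-methoxyphenyl]-3-[4-(benzyloxy)-3,5-dimethoxyphenyl]propan-1-ol
Conditions: LiBH4, MeOH (1 equiv), Et2O, 0 °C
Reagents that add atoms: none
Why: Reductive cleavage of the N-acyl oxazolidinone by hydride attack at the exocyclic carbonyl should give the primary alcohol without touching the aryl bromide, and the transient aldehyde is reduced faster than it enolises, so the centre stays R.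

Step 11
Reactants: 17 (2R)-2-[2-(benzyloxy)-5-bromo-3-methoxyphenyl]-3-[4-(benzyloxy)-3,5-dimethoxyphenyl]propan-1-ol
Product: 18 tert-butyl{[(2R)-2-[2-(benzyloxy)-5-bromo-3-methoxyphenyl]-3-[4-(benzyloxy)-3,5-dimethoxyphenyl]propyl]oxy}dimethylsilane
Conditions: TBSCl, imidazole, DMF, rt
Reagents that add atoms: tert-butyldimethylsilyl chloride, CC(C)(C)[Si](C)(C)Cl
Why: Imidazole-promoted silylation of the unhindered primary alcohol is reliable and gives an ether that survives the Heck, hydrogenation and Ag2O steps.

Step 12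
Reactants: 18 tert-butyl{[(2R)-2-[2-(benzyloxy)-5-bromo-3-methoxyphenyl]-3-[4-(benzyloxy)-3,5-dimethoxyphenyl]propyl]oxy}dimethylsilane; 19 methyl acrylate
Product: 20 methyl (2E)-3-{4-(benzyloxy)-3-[(2R)-1-[4-(benzyloxy)-3,5-dimethoxyphenyl]-3-[(tert-butyldimethylsilyl)oxy]propan-2-yl]-5-methoxyphenyl}prop-2-enoate
Conditions: Pd(OAc)2 (5 mol %), P(o-tol)3 (10 mol %), Et3N, DMF, 100 °C
Reagents that add atoms: none
Why: Mizoroki–Heck reaction, in which the aryl bromide (no ortho substituent) adds oxidatively to zerovalent palladium and syn insertion of the acrylate followed by beta-hydride elimination should give the E cinnamate.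

Step 13
Reactants: 20 methyl (2E)-3-{4-(benzyloxy)-3-[(2R)-1-[4-(benzyloxy)-3,5-dimethoxyphenyl]-3-[(tert-butyldimethylsilyl)oxy]propan-2-yl]-5-methoxyphenyl}prop-2-enoate
Product: 21 methyl 3-{4-hydroxy-3-[(2R)-1-[(tert-butyldimethylsilyl)oxy]-3-(4-hydroxy-3,5-dimethoxyphenyl)propan-2-yl]-5-methoxyphenyl}propanoate
Conditions: H2 (1 atm), 10% Pd/C, EtOAc, rt
Reagents that add atoms: none
Why: A single catalytic hydrogenation should saturate the cinnamate double bond and hydrogenolyse both aryl benzyl ethers, while the neutral aprotic solvent preserves the silyl ether and the molecule has no other benzylic C–O bond.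

Step 14
Reactants: 21 methyl 3-{4-hydroxy-3-[(2R)-1-[(tert-butyldimethylsilyl)oxy]-3-(4-hydroxy-3,5-dimethoxyphenyl)propan-2-yl]-5-methoxyphenyl}propanoate
Product: 23 methyl 3-[(2S,3R)-3-{[(tert-butyldimethylsilyl)oxy]methyl}-2-(4-hydroxy-3,5-dimethoxyphenyl)-7-methoxy-2,3-dihydro-1-benzofuran-5-yl]propanoate, via para-quinone methide 22 (not isolated)
Conditions: Ag2O (1.5 equiv), CH2Cl2, rt, dark
Reagents that add atoms: none
Why: Ag2O should remove two electrons and two protons (the phenolic hydrogen and one C2 hydrogen) from the 2,6-dimethoxyphenol of 21 to give the para-quinone methide 22, whose exocyclic carbon is then attacked by the ring A phenol oxygen in a 1,6-conjugate addition that forms C2–O1 and restores the aromatic syringyl ring. The closest known reaction type is the Ag2O oxidation of 4-alkyl-2,6-dimethoxyphenols to para-quinone methides and their capture by phenols, the ring-closing half of oxidative 8–5 phenol coupling that leads to trans-phenylcoumarans. The dihydrofuran ring closes in 5-exo-trig mode, the C2=C bond of the methide lying outside the new ring. The new C2 centre is controlled by the existing C3 centre: in the cyclisation transition state the CH2OTBS group on C3 and the quinone methide ring on C2 should avoid each other, giving the 2,3-trans (2S,3R) isomer, which is also the more stable one. The step needs oxidation at the syringol and not at the ring A phenol, which rests on the second methoxy group (lower oxidation potential, better stabilised methide) and on fast hydrogen exchange between phenol and phenoxyl that funnels oxidation to the syringyl site; it also needs ring closure to outrun prototropic shift of 22 to the stilbene, which rests on the intramolecular five-membered closure and the absence of soluble base. The silyl ether prevents loss of formaldehyde from 22 and adds bulk that reinforces the trans preference.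

Step 15
Reactants: 23 methyl 3-[(2S,3R)-3-{[(tert-butyldimethylsilyl)oxy]methyl}-2-(4-hydroxy-3,5-dimethoxyphenyl)-7-methoxy-2,3-dihydro-1-benzofuran-5-yl]propanoate
Product: 24 methyl 3-[(2S,3R)-2-(4-hydroxy-3,5-dimethoxyphenyl)-3-(hydroxymethyl)-7-methoxy-2,3-dihydro-1-benzofuran-5-yl]propanoate
Conditions: Bu4NF, AcOH, THF, 0 °C to rt
Reagents that add atoms: none
Why: Fluoride-mediated desilylation buffered with acetic acid should free the primary alcohol without exposing the methyl ester or the phenolic benzylic ether to basic fluoride, and neither C2 nor C3 is involved.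

Compound list
1 | 4-bromo-2-methoxyphenol | COc1cc(Br)ccc1O | starting material
2 | allyl bromide (3-bromoprop-1-ene) | C=CCBr | starting material
3 | 1-(allyloxy)-4-bromo-2-methoxybenzene | COc1cc(Br)ccc1OCC=C | intermediate
4 | 2-allyl-4-bromo-6-methoxyphenol | COc1cc(Br)cc(CC=C)c1O | intermediate
5 | 1-allyl-2-(benzyloxy)-5-bromo-3-methoxybenzene | COc1cc(Br)cc(CC=C)c1OCc1ccccc1 | intermediate
6 | [2-(benzyloxy)-5-bromo-3-methoxyphenyl]acetaldehyde | COc1cc(Br)cc(CC=O)c1OCc1ccccc1 | intermediate (not isolated)
7 | [2-(benzyloxy)-5-bromo-3-methoxyphenyl]acetic acid | COc1cc(Br)cc(CC(=O)O)c1OCc1ccccc1 | intermediate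
8 | (R)-4-benzyl-1,3-oxazolidin-2-one | O=C1N[C@H](Cc2ccccc2)CO1 | starting material
9 | [2-(benzyloxy)-5-bromo-3-methoxyphenyl]acetic pivalic anhydride | COc1cc(Br)cc(CC(=O)OC(=O)C(C)(C)C)c1OCc1ccccc1 | intermediate (not isolated)
10 | (4R)-4-benzyl-3-{[2-(benzyloxy)-5-bromo-3-methoxyphenyl]acetyl}-1,3-oxazolidin-2-one | COc1cc(Br)cc(CC(=O)N2[C@H](Cc3ccccc3)COC2=O)c1OCc1ccccc1 | intermediate
11 | syringaldehyde (4-hydroxy-3,5-dimethoxybenzaldehyde) | COc1cc(C=O)cc(OC)c1O | starting material
12 | 4-(benzyloxy)-3,5-dimethoxybenzaldehyde | COc1cc(C=O)cc(OC)c1OCc1ccccc1 | intermediate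
13 | [4-(benzyloxy)-3,5-dimethoxyphenyl]methanol | COc1cc(CO)cc(OC)c1OCc1ccccc1 | intermediate
14 | 2-(benzyloxy)-5-(bromomethyl)-1,3-dimethoxybenzene | COc1cc(CBr)cc(OC)c1OCc1ccccc1 | intermediate
15 | sodium (Z)-enolate of 10 | [Na+].[O-]/C(=C\c1cc(Br)cc(OC)c1OCc1ccccc1)N1[C@H](Cc2ccccc2)COC1=O | intermediate (not isolated)
16 | (4R)-4-benzyl-3-[(2R)-2-[2-(benzyloxy)-5-bromo-3-methoxyphenyl]-3-[4-(benzyloxy)-3,5-dimethoxyphenyl]propanoyl]-1,3-oxazolidin-2-one | O=C(N1[C@H](Cc2ccccc2)COC1=O)[C@H](Cc1cc(OC)c(OCc2ccccc2)c(OC)c1)c1cc(Br)cc(OC)c1OCc1ccccc1 | intermediate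
17 | (2R)-2-[2-(benzyloxy)-5-bromo-3-methoxyphenyl]-3-[4-(benzyloxy)-3,5-dimethoxyphenyl]propan-1-ol | OC[C@H](Cc1cc(OC)c(OCc2ccccc2)c(OC)c1)c1cc(Br)cc(OC)c1OCc1ccccc1 | intermediate
18 | tert-butyl{[(2R)-2-[2-(benzyloxy)-5-bromo-3-methoxyphenyl]-3-[4-(benzyloxy)-3,5-dimethoxyphenyl]propyl]oxy}dimethylsilane | CC(C)(C)[Si](C)(C)OC[C@H](Cc1cc(OC)c(OCc2ccccc2)c(OC)c1)c1cc(Br)cc(OC)c1OCc1ccccc1 | intermediate
19 | methyl acrylate | C=CC(=O)OC | starting material
20 | methyl (2E)-3-{4-(benzyloxy)-3-[(2R)-1-[4-(benzyloxy)-3,5-dimethoxyphenyl]-3-[(tert-butyldimethylsilyl)oxy]propan-2-yl]-5-methoxyphenyl}prop-2-enoate | COC(=O)/C=C/c1cc(OC)c(OCc2ccccc2)c(c1)[C@H](CO[Si](C)(C)C(C)(C)C)Cc1cc(OC)c(OCc2ccccc2)c(OC)c1 | intermediate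
21 | methyl 3-{4-hydroxy-3-[(2R)-1-[(tert-butyldimethylsilyl)oxy]-3-(4-hydroxy-3,5-dimethoxyphenyl)propan-2-yl]-5-methoxyphenyl}propanoate | COC(=O)CCc1cc(OC)c(O)c(c1)[C@H](CO[Si](C)(C)C(C)(C)C)Cc1cc(OC)c(O)c(OC)c1 | intermediate
22 | methyl 3-{3-[(2R)-1-[(tert-butyldimethylsilyl)oxy]-3-(3,5-dimethoxy-4-oxocyclohexa-2,5-dien-1-ylidene)propan-2-yl]-4-hydroxy-5-methoxyphenyl}propanoate (para-quinone methide) | COC(=O)CCc1cc(OC)c(O)c(c1)[C@H](CO[Si](C)(C)C(C)(C)C)C=C1C=C(OC)C(=O)C(OC)=C1 | intermediate (not isolated)
23 | methyl 3-[(2S,3R)-3-{[(tert-butyldimethylsilyl)oxy]methyl}-2-(4-hydroxy-3,5-dimethoxyphenyl)-7-methoxy-2,3-dihydro-1-benzofuran-5-yl]propanoate | COC(=O)CCc1cc(OC)c2c(c1)[C@H](CO[Si](C)(C)C(C)(C)C)[C@@H](c1cc(OC)c(O)c(OC)c1)O2 | intermediate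
24 | methyl 3-[(2S,3R)-2-(4-hydroxy-3,5-dimethoxyphenyl)-3-(hydroxymethyl)-7-methoxy-2,3-dihydro-1-benzofuran-5-yl]propanoate | COC(=O)CCc1cc(OC)c2c(c1)[C@H](CO)[C@@H](c1cc(OC)c(O)c(OC)c1)O2 | target

Total step count: 15. Longest linear sequence: 12 steps (steps 1–5 and 9–15, from 4-bromo-2-methoxyphenol); the bromide 14 comes from a three-step side branch (steps 6–8).

Steps most likely to fail

Step 14. Oxidation may begin at the ring A phenol, whose para benzylic CH2 can then be dehydrogenated or lead to oligomers, instead of at the syringol. The fallback sets out from 20 and postpones saturation of the side chain, so that during the oxidation the ring A phenol is conjugated to the acrylate: it is harder to oxidise and has no para benzylic hydrogen. The two benzyl ethers of 20 are removed without reducing the alkene (BCl3, pentamethylbenzene, CH2Cl2, −78 °C; the primary silyl ether, the ester and the aryl methyl ethers should survive at this temperature) to give the cinnamate diphenol F1. Ag2O in CH2Cl2 should then oxidise only the syringol to the cinnamate quinone methide F2, which closes to the dihydrobenzofuran cinnamate F3, as in the known Ag2O chemistry of ferulate-type phenols. Brief hydrogenation of the side-chain alkene (H2, Pd/C, EtOAc), a known selective reduction of phenylcoumaran cinnamates, comes back to the route at 23.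

Step 9. The alpha-aryl centre of the product is doubly activated and may epimerise by proton exchange with enolate, facial selectivity may be eroded, and the electron-rich benzylic bromide may decompose before it is captured. The fallback avoids enolate alkylation: it sets out from acid 7 and aldehyde 12, which are joined by Perkin condensation (Ac2O, Et3N, 110 °C) to the (E)-2,3-diarylacrylic acid F4. Asymmetric hydrogenation of this alpha-aryl cinnamic acid (H2, Ru(OAc)2(H8-BINAP), MeOH, the ligand antipode chosen so that the 2R acid forms) should give the (2R)-2,3-diarylpropanoic acid F5 with the aryl bromide intact. Reduction with BH3·THF comes back to the route at 17, bypassing steps 5, 9 and 10.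

Step 4. Ozone may attack the electron-rich arene or the benzylic ether C–H bonds, and the enolisable arylacetaldehyde may self-condense in the one-flask sequence. The fallback sets out from 5 and replaces the ozonide pathway by glycol cleavage: osmium-catalysed dihydroxylation (OsO4 cat., NMO, acetone/H2O) should give the stable, purifiable racemic diol F6, whose cleavage with NaIO4 (THF/H2O) releases aldehyde 6 under neutral conditions; immediate chlorite oxidation (NaClO2, NaH2PO4, 2-methyl-2-butene) comes back to the route at 7.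

Further compounds
F1 | step 14 | methyl (2E)-3-{3-[(2R)-1-[(tert-butyldimethylsilyl)oxy]-3-(4-hydroxy-3,5-dimethoxyphenyl)propan-2-yl]-4-hydroxy-5-methoxyphenyl}prop-2-enoate | COC(=O)/C=C/c1cc(OC)c(O)c(c1)[C@H](CO[Si](C)(C)C(C)(C)C)Cc1cc(OC)c(O)c(OC)c1
F2 | step 14 | methyl (2E)-3-{3-[(2R)-1-[(tert-butyldimethylsilyl)oxy]-3-(3,5-dimethoxy-4-oxocyclohexa-2,5-dien-1-ylidene)propan-2-yl]-4-hydroxy-5-methoxyphenyl}prop-2-enoate | COC(=O)/C=C/c1cc(OC)c(O)c(c1)[C@H](CO[Si](C)(C)C(C)(C)C)C=C1C=C(OC)C(=O)C(OC)=C1
F3 | step 14 | methyl (2E)-3-[(2S,3R)-3-{[(tert-butyldimethylsilyl)oxy]methyl}-2-(4-hydroxy-3,5-dimethoxyphenyl)-7-methoxy-2,3-dihydro-1-benzofuran-5-yl]prop-2-enoate | COC(=O)/C=C/c1cc(OC)c2c(c1)[C@H](CO[Si](C)(C)C(C)(C)C)[C@@H](c1cc(OC)c(O)c(OC)c1)O2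
F4 | step 9 | (2E)-2-[2-(benzyloxy)-5-bromo-3-methoxyphenyl]-3-[4-(benzyloxy)-3,5-dimethoxyphenyl]prop-2-enoic acid | OC(=O)/C(=C/c1cc(OC)c(OCc2ccccc2)c(OC)c1)c1cc(Br)cc(OC)c1OCc1ccccc1
F5 | step 9 | (2R)-2-[2-(benzyloxy)-5-bromo-3-methoxyphenyl]-3-[4-(benzyloxy)-3,5-dimethoxyphenyl]propanoic acid | OC(=O)[C@H](Cc1cc(OC)c(OCc2ccccc2)c(OC)c1)c1cc(Br)cc(OC)c1OCc1ccccc1
F6 | step 4 | 3-[2-(benzyloxy)-5-bromo-3-methoxyphenyl]propane-1,2-diol (racemic) | COc1cc(Br)cc(CC(O)CO)c1OCc1ccccc1
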